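**Strategy.** The route rests on disconnecting the pyranone ring between the ketone carbon C4 and the methyl-bearing C3. The O1–C2(Me)–C3(Me)–C4(=O) segment is read as an aryl (S)-but-3-en-2-yl ether plus an ortho formyl group, so an NHC-catalysed intramolecular hydroacylation closes the ring, makes the C3–C4 bond and turns the terminal =CH2 into the C3 methyl in one isomerisation. The precursor is a fully substituted salicylaldehyde in which a dihydrocoumarin lactone masks both the C5 hydroxyl and the carboxylic acid. The benzylic centre comes from an organocatalytic Friedel–Crafts step, C2 from (R)-but-3-en-2-ol, and the cis C3 configuration from a final kinetic protonation.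

Key step: step 8

Remark: C2, C3, C4, C5 in the text are the chroman-4-one locants of the target; intermediates 4–13 are named as chroman-2-ones (dihydrocoumarins) and tricycle 14 as a pyrano[2,3-f]chromene.

**Step 1**
Reactants: 1 3,5-dimethoxyphenol; 2 (E)-oct-2-enal
Product: 4 (4R)-5,7-dimethoxy-4-pentylchroman-2-ol (both C2 anomers), via hydroxy aldehyde 3 (not isolated)
Conditions: (S)-α,α-diphenylprolinol trimethylsilyl ether (20 mol%), PhCO2H (20 mol%), toluene, 0 °C to rt
Reagents that add atoms: none
Why: Iminium-ion organocatalytic Friedel–Crafts alkylation followed by hemiacetalisation: the phenol carbon ortho to OH attacks the β-carbon of the (E)-iminium ion of 2 from the face opposite the diphenyl(silyloxy)methyl group, which for the (S)-catalyst should give the (R)-benzylic centre, and the free OH then closes onto the aldehyde.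

**Step 2**
Reactants: 4 (4R)-5,7-dimethoxy-4-pentylchroman-2-ol
Product: 5 (R)-5,7-dimethoxy-4-pentylchroman-2-one
Conditions: Dess–Martin periodinane, CH2Cl2, rt
Reagents that add atoms: none
Why: Dess–Martin oxidation of a lactol to the lactone; the benzylic centre is not involved.

**Step 3**
Reactants: 5 (R)-5,7-dimethoxy-4-pentylchroman-2-one
Product: 6 (R)-5,7-dimethoxy-2-oxo-4-pentylchromane-8-carbaldehyde
Conditions: Cl2CHOMe, TiCl4, CH2Cl2, −78 to 0 °C; then H2O
Reagents that add atoms: dichloromethyl methyl ether, COC(Cl)Cl; water, O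
Why: Rieche formylation should go to C8, which is para to the 5-OMe and ortho to the 7-OMe, because C6 is screened by the 5-OMe methyl group that the C4 side chain forces toward it.

**Step 4**
Reactants: 6 (R)-5,7-dimethoxy-2-oxo-4-pentylchromane-8-carbaldehyde
Product: 7 (R)-7-hydroxy-5-methoxy-2-oxo-4-pentylchromane-8-carbaldehyde
Conditions: BCl3, CH2Cl2, −78 to 0 °C; then H2O
Reagents that add atoms: none
Why: Chelation-controlled ether cleavage: boron bound to the formyl oxygen reaches only the 7-OMe ortho to it (the other ortho oxygen is the lactone oxygen), so the 5-OMe should survive.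

**Step 5**
Reactants: 8 2-methylbut-3-en-2-ol
Product: 9 tert-butyl (2-methylbut-3-en-2-yl) carbonate
Conditions: n-BuLi, THF, 0 °C; Boc2O, 0 °C to rt; H2O work-up
Reagents that add atoms: di-tert-butyl dicarbonate, CC(C)(C)OC(=O)OC(=O)OC(C)(C)C
Why: O-acylation of the lithium alkoxide of a tertiary alcohol with Boc2O gives the mixed carbonate.

**Step 6**
Reactants: 7 (R)-7-hydroxy-5-methoxy-2-oxo-4-pentylchromane-8-carbaldehyde; 9 tert-butyl (2-methylbut-3-en-2-yl) carbonate
Product: 11 (R)-7-hydroxy-5-methoxy-6-(3-methylbut-2-en-1-yl)-2-oxo-4-pentylchromane-8-carbaldehyde, via 1,1-dimethylallyl aryl ether 10 (not isolated)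
Conditions: Pd(PPh3)4 (5 mol%), THF, 0 °C to rt; filtration through silica; then toluene, 110 °C
Reagents that add atoms: none
Why: Pd-catalysed decarboxylative O-allylation (Tsuji–Trost) should give the tertiary 1,1-dimethylallyl ether kinetically, and its aromatic Claisen rearrangement can end only at C6, the single unsubstituted ortho position, delivering the linear prenyl group.

**Step 7**
Reactants: 11 (R)-7-hydroxy-5-methoxy-6-(3-methylbut-2-en-1-yl)-2-oxo-4-pentylchromane-8-carbaldehyde; 12 (R)-but-3-en-2-ol
Product: 13 (R)-7-{[(S)-but-3-en-2-yl]oxy}-5-methoxy-6-(3-methylbut-2-en-1-yl)-2-oxo-4-pentylchromane-8-carbaldehyde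
Conditions: PPh3, DIAD, toluene, 0 °C to rt
Reagents that add atoms: none
Why: Mitsunobu etherification of the acidic o-formylphenol proceeds by SN2 inversion at the carbinol carbon, converting (R)-12 into the (S)-aryl ether that becomes C2 of the target.

**Step 8**
Reactants: 13 (R)-7-{[(S)-but-3-en-2-yl]oxy}-5-methoxy-6-(3-methylbut-2-en-1-yl)-2-oxo-4-pentylchromane-8-carbaldehyde
Product: 14 (4R,8S,9S)-5-methoxy-8,9-dimethyl-6-(3-methylbut-2-en-1-yl)-4-pentyl-3,4,8,9-tetrahydro-2H,10H-pyrano[2,3-f]chromene-2,10-dione (mainly this trans isomer; its 9R epimer is taken along)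
Conditions: 3-mesityl-5,6,7,8-tetrahydro-4H-cyclohepta[d]thiazol-3-ium perchlorate (20 mol%), DBU (20 mol%), 1,4-dioxane, 120 °C (sealed tube)
Reagents that add atoms: none
Why: The thiazol-2-ylidene adds to the formyl group and proton transfer gives the enaminol (Breslow) intermediate, whose carbinol carbon bonds to the internal alkene carbon while its O–H proton passes to the terminal =CH2 in a concerted, asynchronous five-membered (Conia-ene-like) transition state; loss of the carbene then releases the ketone. The closest known reaction type is the NHC-catalysed intramolecular hydroacylation of unactivated alkenes in 2-(allyloxy)benzaldehydes to 3-methylchroman-4-ones. The pyranone ring closes in the 6-exo-trig mode and the terminal alkene carbon becomes the C3 methyl group (C9 methyl of 14). The new stereocentre C3 (C9 of 14) forms next to the chiral-pool C2 centre (C8 of 14); being α to the ketone with DBU present, it should settle mainly as the trans (8S,9S) isomer, and its final configuration is deliberately left to step 10. The step needs C–C bond formation at the internal alkene carbon rather than benzoin coupling or attack on the prenyl group: the cyclic proton-transfer geometry admits only the tethered terminal alkene, and the two ortho oxygens twist the enaminol out of the arene plane, which pre-organises ring closure and hinders dimerisation. The lactone carbonyl cannot be reached intramolecularly by the enaminol carbon, and DBU is kept no higher than the azolium loading to limit retro-oxa-Michael opening at the oxygen-bearing centre.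

**Step 9**
Reactants: 14 (4R,8S,9S)-5-methoxy-8,9-dimethyl-6-(3-methylbut-2-en-1-yl)-4-pentyl-3,4,8,9-tetrahydro-2H,10H-pyrano[2,3-f]chromene-2,10-dione
Product: 15 (R)-3-[(2S,3S)-5-hydroxy-7-methoxy-2,3-dimethyl-8-(3-methylbut-2-en-1-yl)-4-oxochroman-6-yl]octanoic acid (with its 3R epimer)
Conditions: LiOH (3 equiv), THF/H2O, 0 °C; then 1 M HCl to pH 3–4, 0 °C
Reagents that add atoms: lithium hydroxide, [Li+].[OH-]
Why: Saponification of the aryl lactone is fast at 0 °C and the C5 phenoxide it releases deactivates the ketone toward enolisation and retro-oxa-Michael opening, while any C3 epimerisation is irrelevant because C3 is reset in step 10.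

**Step 10**
Reactants: 15 (R)-3-[(2S,3S)-5-hydroxy-7-methoxy-2,3-dimethyl-8-(3-methylbut-2-en-1-yl)-4-oxochroman-6-yl]octanoic acid
Product: 17 (R)-3-[(2S,3R)-5-hydroxy-7-methoxy-2,3-dimethyl-8-(3-methylbut-2-en-1-yl)-4-oxochroman-6-yl]octanoic acid (target), via tris(trimethylsilyl) enol ether 16 (not isolated)
Conditions: TMSOTf (5 equiv), Et3N (7 equiv), CH2Cl2, 0 °C to rt; then 1 M HCl/THF, −20 to 0 °C
Reagents that add atoms: trimethylsilyl trifluoromethanesulfonate, C[Si](C)(C)OS(=O)(=O)C(F)(F)F (its silyl groups are in intermediate 16 only and leave again on hydrolysis)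
Why: Soft enolisation/silylation followed by kinetic protodesilylation of the silyl enol ether: C3 is the only enolisable position, the C2 methyl of the 4-silyloxy-2H-chromene sits pseudo-axial to avoid A(1,2) strain with the C3 methyl, and irreversible C-protonation anti to it should place the two methyls cis (3R), while the silyl ester and aryl silyl ether hydrolyse in the same work-up.

**Compound list**
1 | 3,5-dimethoxyphenol | COc1cc(O)cc(OC)c1 | starting material
2 | (E)-oct-2-enal | CCCCC/C=C/C=O | starting material
3 | (R)-3-(2-hydroxy-4,6-dimethoxyphenyl)octanal | CCCCC[C@H](CC=O)c1c(O)cc(OC)cc1OC | intermediate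
4 | (4R)-5,7-dimethoxy-4-pentylchroman-2-ol (both C2 anomers) | CCCCC[C@H](CC(O)O2)c1c2cc(OC)cc1OC | intermediate
5 | (R)-5,7-dimethoxy-4-pentylchroman-2-one | CCCCC[C@H](CC(=O)O2)c1c2cc(OC)cc1OC | intermediate
6 | (R)-5,7-dimethoxy-2-oxo-4-pentylchromane-8-carbaldehyde | CCCCC[C@H](CC(=O)O2)c1c2c(C=O)c(OC)cc1OC | intermediate
7 | (R)-7-hydroxy-5-methoxy-2-oxo-4-pentylchromane-8-carbaldehyde | CCCCC[C@H](CC(=O)O2)c1c2c(C=O)c(O)cc1OC | intermediate
8 | 2-methylbut-3-en-2-ol | C=CC(C)(C)O | starting material
9 | tert-butyl (2-methylbut-3-en-2-yl) carbonate | C=CC(C)(C)OC(=O)OC(C)(C)C | intermediate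
10 | (R)-5-methoxy-7-[(2-methylbut-3-en-2-yl)oxy]-2-oxo-4-pentylchromane-8-carbaldehyde | CCCCC[C@H](CC(=O)O2)c1c2c(C=O)c(OC(C)(C)C=C)cc1OC | intermediate
11 | (R)-7-hydroxy-5-methoxy-6-(3-methylbut-2-en-1-yl)-2-oxo-4-pentylchromane-8-carbaldehyde | CCCCC[C@H](CC(=O)O2)c1c2c(C=O)c(O)c(CC=C(C)C)c1OC | intermediate
12 | (R)-but-3-en-2-ol | O[C@H](C)C=C | starting material
13 | (R)-7-{[(S)-but-3-en-2-yl]oxy}-5-methoxy-6-(3-methylbut-2-en-1-yl)-2-oxo-4-pentylchromane-8-carbaldehyde | CCCCC[C@H](CC(=O)O2)c1c2c(C=O)c(O[C@@H](C)C=C)c(CC=C(C)C)c1OC | intermediate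
14 | (4R,8S,9S)-5-methoxy-8,9-dimethyl-6-(3-methylbut-2-en-1-yl)-4-pentyl-3,4,8,9-tetrahydro-2H,10H-pyrano[2,3-f]chromene-2,10-dione (major C9 epimer) | CCCCC[C@H](CC(=O)O3)c1c3c2c(c(CC=C(C)C)c1OC)O[C@@H](C)[C@H](C)C2=O | intermediate
15 | (R)-3-[(2S,3S)-5-hydroxy-7-methoxy-2,3-dimethyl-8-(3-methylbut-2-en-1-yl)-4-oxochroman-6-yl]octanoic acid (major C3 epimer) | CCCCC[C@H](CC(=O)O)c1c(O)c2c(c(CC=C(C)C)c1OC)O[C@@H](C)[C@H](C)C2=O | intermediate
16 | trimethylsilyl (R)-3-[(S)-7-methoxy-2,3-dimethyl-8-(3-methylbut-2-en-1-yl)-4,5-bis(trimethylsilyloxy)-2H-chromen-6-yl]octanoate | CCCCC[C@H](CC(=O)O[Si](C)(C)C)c1c(O[Si](C)(C)C)c2c(c(CC=C(C)C)c1OC)O[C@@H](C)C(C)=C2O[Si](C)(C)C | intermediate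
17 | (R)-3-[(2S,3R)-5-hydroxy-7-methoxy-2,3-dimethyl-8-(3-methylbut-2-en-1-yl)-4-oxochroman-6-yl]octanoic acid | CCCCC[C@H](CC(=O)O)c1c(O)c2c(c(CC=C(C)C)c1OC)O[C@@H](C)[C@@H](C)C2=O | target

**Step count.** Total: 10 steps. Longest linear sequence: 9 steps (steps 1–4 and 6–10; step 5 is a side branch).

**Steps most likely to fail**

1. Step 8. Carbene addition to the doubly ortho-substituted formyl group may be too slow. Thermal Claisen pathways of the 1-methylallyl ether, or base-mediated retro-oxa-Michael opening and reclosure of the product (eroding the oxygen-bearing centre), could then compete at 120 °C. The fallback is a neutral radical ring closure that sets out from aldehyde 13. Pinnick oxidation (NaClO2, NaH2PO4, 2-methylbut-2-ene, t-BuOH/H2O) would give (R)-7-{[(S)-but-3-en-2-yl]oxy}-5-methoxy-6-(3-methylbut-2-en-1-yl)-2-oxo-4-pentylchromane-8-carboxylic acid F1. Treatment with (PhSe)2 and PBu3 would convert it into the Se-phenyl selenoester F2. Slow addition of Bu3SnH with AIBN in benzene at 80 °C would generate the aroyl radical, whose 6-exo-trig cyclisation onto the terminal alkene and hydrogen transfer from the stannane close the same ring. The fallback rejoins the route at 14.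

2. Step 10. Facial discrimination in the C-protonation of the silyl enol ether may be insufficient, or partial relactonisation may occur in the acidic work-up, leaving a cis/trans mixture. The fallback replaces kinetic by thermodynamic control and sets out from 15: base-mediated equilibration (Et3N, MeOH, rt to 40 °C) to the cis/trans mixture, separation of the cis acid by preparative HPLC, and recycling of recovered 15. It arrives at 17 and makes no new compound (F0).

3. Step 7. The Mitsunobu coupling of the hydrogen-bonded phenol flanked by formyl and prenyl groups may stall, or leak through SN2′ attack or ion-pair return with loss of configuration. The fallback is catalyst-controlled C–O bond formation from 11: Pd-catalysed asymmetric allylic etherification with (E)-but-2-en-1-yl methyl carbonate, Pd2(dba)3·CHCl3 and the enantiomer of the C2-symmetric DACH-phenyl diphosphine ligand that delivers the (S)-branched ether, in CH2Cl2 at rt. It arrives directly at 13 and makes no new compound (F0).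

**Further compounds**
F1 | step 8 | (R)-7-{[(S)-but-3-en-2-yl]oxy}-5-methoxy-6-(3-methylbut-2-en-1-yl)-2-oxo-4-pentylchromane-8-carboxylic acid | CCCCC[C@H](CC(=O)O2)c1c2c(C(=O)O)c(O[C@@H](C)C=C)c(CC=C(C)C)c1OC
F2 | step 8 | Se-phenyl (R)-7-{[(S)-but-3-en-2-yl]oxy}-5-methoxy-6-(3-methylbut-2-en-1-yl)-2-oxo-4-pentylchromane-8-carboselenoate | CCCCC[C@H](CC(=O)O2)c1c2c(C(=O)[Se]c3ccccc3)c(O[C@@H](C)C=C)c(CC=C(C)C)c1OC
F0 | step 10 | none | none
F0 | step 7 | none | none
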